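The runs were computed for an exercise; the scatter is artificial.

| flask | starting material | reagent | protic impurity | remark | time |
|---|---|---|---|---|---|
| oak | 0.10 M | 1 equiv | 2 mM | run made earlier |  |
| alder | 0.10 M | 1.5 equiv | 2 mM | run made earlier |  |
| flask | 0.10 M | 2.00 equiv | 2.00 mM |  | 4.0 h |

| run | time / h | intermediate / % | target / % |
|---|---|---|---|
| oak | 0.500 | 3.1 | 1.0 |
| oak | 0.667 | 3.7 | 1.0 |
| oak | 0.833 | 4.8 | 1.9 |
| oak | 1.00 | 4.6 | 3.1 |
| oak | 1.33 | 5.0 | 3.2 |
| oak | 2.00 | 5.1 | 5.7 |
| oak | 2.50 | 5.7 | 7.3 |
| alder | 0.500 | 4.9 | 1.1 |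
| alder | 0.667 | 5.8 | 2.1 |
| alder | 0.833 | 5.8 | 2.9 |
| alder | 1.00 | 6.7 | 4.3 |
| alder | 1.33 | 7.2 | 5.5 |
| alder | 2.00 | 8.0 | 8.1 |
| alder | 2.50 | 7.3 | 9.5 |

(each reading ± 0.3 percentage points)

* the moment within 4.0 h at which there is most intermediate
* the amount of intermediate, in percent of the starting material charged, at that time

- If I have to name the intermediate peak in this flask now, I start from the balance of starting material, the limiting reagent of the step with the reagent, at 0.10 M against 0.200 M of reagent: intermediate stays below the whole charge, a ceiling too loose to use.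
- I tighten it with one quantity: at its highest reading, alder gives 5.33 % of intermediate per equivalent of reagent, which I call the peak yield per equivalent.
- Oak's last reading gives 5.70 % per equivalent, more than alder's, a gap of 0.37 percentage points against a scatter of 0.3 points on each reading, so I read no rise of the yield per equivalent with reagent, and as my estimate I set the ceiling for this flask at 10.7 %.
- For the floor I take alder's own reading of 8.0 %, assuming that more reagent gives no less, and I place the peak near alder's 2.00 h.
- The forecast says 10.2 % at 2 h, with “a broad, flat maximum”, which stands inside my bracket, 0.50 points under the ceiling.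
- The flask gives 9.49 % at 1.92 h, inside the bracket.

    starting material + reagent → intermediate + released group (k = 0.0170 L mol⁻¹ min⁻¹)
    starting material + protic impurity → quenched substrate (k = 0.460 L mol⁻¹ min⁻¹)
    target → over-reaction product (k = 0.00270 min⁻¹)
    intermediate ⇌ target (K = 2.70, k = 0.0180 min⁻¹)
    starting material → decomposition product (k = 1.50 × 10⁻⁵ min⁻¹)
    intermediate ⇌ isomer of the product (K = 310, k = 0.0100 min⁻¹)

- At 1.92 h this flask holds 8.50 % of isomer of the product. Its peak yield per equivalent is 4.75 %, less than alder's reading. The same flask with 8.00 equiv of reagent has a ceiling of 42.6 % by the same quantity, and it peaks at 24.9 %, which is 3.11 % per equivalent.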